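The dimethylpyran ring fused to ring B is cut across C2–C3 and C4–C4a (chromene numbering), leaving the aryl–O1–C2(CH3)2 unit intact. The key step exploits exactly that unit: as an O-aryl oxocarbenium ion, its atoms C4a=C8a–O1=C2 behave as a cationic 2-oxadiene that takes up vinyl acetate, an acetylene equivalent, in a formal [4+2] annulation; loss of acetic acid then unveils the C3=C4 alkene in the same operation. The precursor is merely the isopropenyl ether of 4-bromo-2-iodophenol. Iodine is afterwards exchanged for prenyl and bromine for boron, and the C2 stereocentre of ring C is set by ligand-controlled conjugate addition of the arylboronic acid to a 7-silyloxychromone.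

Key step: step 2

Assumption: the stereodescriptor of the target corresponds to 2R at C2 of ring C (mirror image of the natural 2S flavanone series); the dimethylpyran ring fused to ring B is numbered as a chromene (O1, C2, C3, C4, C4a to C8a).

Step 1
Reactants: 1 4-bromo-2-iodophenol; 2 isopropenylboronic acid pinacol ester
Product: 3 aryl isopropenyl ether (4-bromo-2-iodo-1-(prop-1-en-2-yloxy)benzene)
Conditions: Cu(OAc)2 (20 mol %), pyridine (3 equiv), 4 Å molecular sieves, O2 (1 atm), CH2Cl2, 23 °C
Reagents that add atoms: none
Why: Chan–Lam oxidative C–O coupling, in which the phenoxide and the alkenyl group transferred from boron meet on copper and reductive elimination from trivalent copper gives the enol ether, the aryl halides being inert at room temperature.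

Step 2
Reactants: 3 aryl isopropenyl ether; 4 vinyl acetate
Product: 7 bromoiodochromene (6-bromo-8-iodo-2,2-dimethyl-2H-chromene), via alpha-chloro ether 5 (not isolated), via 4-acetoxychroman 6 (not isolated)
Conditions: HCl (1.0 equiv, 2 M in Et2O), CH2Cl2, −78 °C; then 4 (3 equiv), SnCl4 (30 mol %), −78 → 23 °C
Reagents that add atoms: none
Why: Proposed new method: Markovnikov addition of HCl to the enol ether should give the tertiary alpha-chloro ether 5, which SnCl4 ionises to the O-aryl oxocarbenium ion; the CH2 terminus of vinyl acetate attacks its carbon (C2–C3 bond), the acetoxy-stabilised cation so formed is captured by the free ortho carbon of the aryl ether (C4–C4a bond) to give 4-acetoxychroman 6, and E1 ionisation of this benzylic, oxygen-conjugated acetate expels acetic acid to leave the C3=C4 alkene. The closest known reaction type is the oxa-Povarov reaction, the SnCl4-mediated formal [4+2] of aldehyde-derived O-aryl oxocarbenium ions with alkenes to give chromans; a ketone-derived ion, an enol ester as the two-carbon partner and the eliminative finish go beyond it. The pyran ring is closed in the second bond-forming event by intramolecular Friedel–Crafts attack, 6-exo-trig with respect to the acyloxycarbenium carbon and assisted by the gem-dimethyl group. The only stereocentre created, C4 of 6, is racemic and is erased by the elimination. The step needs cross-selectivity over self-addition of 3 and ortho regiochemistry: pre-forming 5 with one equivalent of HCl leaves no free enol ether, vinyl acetate does not polymerise cationically and gives a cation electrophilic enough for the halogen-deactivated ring, iodine blocks the second ortho position and bromine the para position.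

Step 3
Reactants: 7 bromoiodochromene; 8 prenyl bromide
Product: 10 bromoprenylchromene (6-bromo-2,2-dimethyl-8-(3-methylbut-2-en-1-yl)-2H-chromene), via aryl Grignard reagent 9 (not isolated)
Conditions: i-PrMgCl·LiCl (1.05 equiv), THF, −20 °C; then CuBr·SMe2 (10 mol %), 8 (1.3 equiv), −20 → 0 °C
Reagents that add atoms: none
Why: Iodine–magnesium exchange is much faster than bromine–magnesium exchange and is accelerated by the ortho ether oxygen, and copper-catalysed allylic substitution of prenyl bromide by the aryl Grignard reagent in THF should occur at the unhindered primary carbon (SN2 mode) to give the linear prenyl group.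

Step 4
Reactants: 10 bromoprenylchromene
Product: 12 arylboronic acid ([2,2-dimethyl-8-(3-methylbut-2-en-1-yl)-2H-chromen-6-yl]boronic acid), via aryllithium 11 (not isolated)
Conditions: B(OiPr)3 (1.5 equiv), n-BuLi (1.1 equiv), THF/toluene, −78 °C; then 1 M HCl (aq), 0 °C, short contact
Reagents that add atoms: triisopropyl borate CC(C)OB(OC(C)C)OC(C)C; water O
Why: Bromine–lithium exchange at −78 °C outpaces attack of n-BuLi on the borate, the aryllithium is trapped in situ as the borate ate complex (borylation of an organolithium), and brief cold hydrolysis should release the boronic acid without touching the acid-sensitive chromene and prenyl alkenes.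

Step 5
Reactants: 13 7-hydroxychromone
Product: 14 7-silyloxychromone (7-[(tert-butyldimethylsilyl)oxy]-4H-chromen-4-one)
Conditions: TBSCl (1.2 equiv), imidazole (2 equiv), DMF, 23 °C
Reagents that add atoms: tert-butyldimethylsilyl chloride CC(C)(C)[Si](C)(C)Cl
Why: Imidazole-assisted silylation of a phenol, which masks the acidic 7-OH so that the chromone remains a neutral, electrophilic enone in the next step.

Step 6
Reactants: 12 arylboronic acid; 14 7-silyloxychromone
Product: 15 silyl-protected flavanone ((2R)-7-[(tert-butyldimethylsilyl)oxy]-2-[2,2-dimethyl-8-(3-methylbut-2-en-1-yl)-2H-chromen-6-yl]-2,3-dihydro-4H-chromen-4-one)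
Conditions: Pd(OCOCF3)2 (5 mol %), (S)-4-tert-butyl-2-(pyridin-2-yl)-4,5-dihydro-1,3-oxazole (6 mol %), NH4PF6 (30 mol %), H2O (5 equiv), 14 (1.5 equiv), ClCH2CH2Cl, 40 °C
Reagents that add atoms: none
Why: Catalytic asymmetric conjugate addition of an arylboronic acid to a chromone, in which transmetalation gives a cationic aryl complex of divalent palladium that inserts the C2=C3 bond and the palladium enolate is protonated by water; the ligand controls the face of insertion and the (S)-ligand is expected, by analogy with its sense on cyclic enones, to deliver 2R (its enantiomer would be used if the assignment proved opposite).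

Step 7
Reactants: 15 silyl-protected flavanone
Product: 16 target flavanone ((2R)-2-[2,2-dimethyl-8-(3-methylbut-2-en-1-yl)-2H-chromen-6-yl]-7-hydroxy-2,3-dihydro-4H-chromen-4-one)
Conditions: KHF2 (2 equiv), MeOH, 23 °C
Reagents that add atoms: none
Why: Fluoride-mediated cleavage of a phenolic silyl ether under slightly acidic conditions, which should avoid the base-induced retro-oxa-Michael ring opening that would racemise C2 and should leave the chromene and prenyl groups untouched.

Compound list
1 | 4-bromo-2-iodophenol | Oc1ccc(Br)cc1I | starting material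
2 | isopropenylboronic acid pinacol ester (4,4,5,5-tetramethyl-2-(prop-1-en-2-yl)-1,3,2-dioxaborolane) | CC(=C)B1OC(C)(C)C(C)(C)O1 | starting material
3 | 4-bromo-2-iodo-1-(prop-1-en-2-yloxy)benzene | CC(=C)Oc1ccc(Br)cc1I | intermediate
4 | vinyl acetate | C=COC(C)=O | starting material
5 | 4-bromo-1-[(2-chloropropan-2-yl)oxy]-2-iodobenzene (alpha-chloro ether, not isolated) | CC(C)(Cl)Oc1ccc(Br)cc1I | intermediate
6 | 6-bromo-8-iodo-2,2-dimethyl-3,4-dihydro-2H-chromen-4-yl acetate (racemic, not isolated) | CC(=O)OC1CC(C)(C)Oc2c(I)cc(Br)cc21 | intermediate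
7 | 6-bromo-8-iodo-2,2-dimethyl-2H-chromene | CC1(C)C=Cc2cc(Br)cc(I)c2O1 | intermediate
8 | prenyl bromide (1-bromo-3-methylbut-2-ene) | CC(C)=CCBr | starting material
9 | (6-bromo-2,2-dimethyl-2H-chromen-8-yl)magnesium chloride (LiCl complex, not isolated) | CC1(C)C=Cc2cc(Br)cc([Mg]Cl)c2O1 | intermediate
10 | 6-bromo-2,2-dimethyl-8-(3-methylbut-2-en-1-yl)-2H-chromene | CC(C)=CCc1cc(Br)cc2c1OC(C)(C)C=C2 | intermediate
11 | [2,2-dimethyl-8-(3-methylbut-2-en-1-yl)-2H-chromen-6-yl]lithium (not isolated) | [Li]c1cc(CC=C(C)C)c2OC(C)(C)C=Cc2c1 | intermediate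
12 | [2,2-dimethyl-8-(3-methylbut-2-en-1-yl)-2H-chromen-6-yl]boronic acid | CC(C)=CCc1cc(B(O)O)cc2c1OC(C)(C)C=C2 | intermediate
13 | 7-hydroxy-4H-chromen-4-one (7-hydroxychromone) | O=c1ccoc2cc(O)ccc12 | starting material
14 | 7-[(tert-butyldimethylsilyl)oxy]-4H-chromen-4-one | CC(C)(C)[Si](C)(C)Oc1ccc2c(c1)occc2=O | intermediate
15 | (2R)-7-[(tert-butyldimethylsilyl)oxy]-2-[2,2-dimethyl-8-(3-methylbut-2-en-1-yl)-2H-chromen-6-yl]-2,3-dihydro-4H-chromen-4-one | CC(C)=CCc1cc([C@H]2CC(=O)c3ccc(O[Si](C)(C)C(C)(C)C)cc3O2)cc2c1OC(C)(C)C=C2 | intermediate
16 | (2R)-2-[2,2-dimethyl-8-(3-methylbut-2-en-1-yl)-2H-chromen-6-yl]-7-hydroxy-2,3-dihydro-4H-chromen-4-one | CC(C)=CCc1cc([C@H]2CC(=O)c3ccc(O)cc3O2)cc2c1OC(C)(C)C=C2 | target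

Total step count: 7
Longest linear sequence: 6 steps (steps 1, 2, 3, 4, 6, 7); step 5 prepares the second fragment.

Steps most likely to fail

1. Step 2 (proposed new method). What may go wrong: self-addition of the oxocarbenium ion to enol ether regenerated by loss of HCl (cyclodimerisation); acid-induced cleavage of the tertiary alkyl aryl ether before the slow ring closure onto the twice halogenated ring; or cationic oligomerisation of the chromene once formed. Fallback with known chemistry, setting out from 1 and coming back to the route at 7: O-alkylation of 1 with 3-chloro-3-methylbut-1-yne (DBU, CuCl2 cat., MeCN, 0 °C) should give the aryl 1,1-dimethylpropargyl ether 4-bromo-2-iodo-1-[(2-methylbut-3-yn-2-yl)oxy]benzene F1. Heating F1 in N,N-diethylaniline at 190 °C should then give 7 by aromatic propargyl Claisen rearrangement, 1,5-hydrogen shift and oxa-6π electrocyclisation. This closes the pyran ring through C4–C4a and O1–C2 and gives up the two-bond annulation, but it secures the same intermediate.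

2. Step 6. What may go wrong: protodeboronation of the electron-rich boronic acid outrunning insertion into the electron-rich 7-silyloxychromone, or insufficient facial discrimination by the ligand. Fallback, setting out from 10 and coming back at 16, in which the stereocentre is obtained by resolution instead of asymmetric C–C bond formation:
- Bromine–lithium exchange of 10 (n-BuLi, THF, −78 °C) and formylation with DMF should give 2,2-dimethyl-8-(3-methylbut-2-en-1-yl)-2H-chromene-6-carbaldehyde F2.
- 2',4'-Dihydroxyacetophenone is selectively protected at the non-chelated hydroxyl (MOMCl, K2CO3, acetone) to give 1-[2-hydroxy-4-(methoxymethoxy)phenyl]ethan-1-one F3.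
- Claisen–Schmidt condensation of F2 with F3 (KOH, EtOH, 23 °C) should give the chalcone (E)-3-[2,2-dimethyl-8-(3-methylbut-2-en-1-yl)-2H-chromen-6-yl]-1-[2-hydroxy-4-(methoxymethoxy)phenyl]prop-2-en-1-one F4.
- Intramolecular oxa-Michael cyclisation (NaOAc, EtOH, reflux) should give the racemic 7-(methoxymethoxy)flavanone F5.
- Acetal cleavage (3 M HCl, MeOH, 50 °C) should give the racemic flavanone F6.
- Preparative chromatography of F6 on a polysaccharide chiral stationary phase should deliver 16.

3. Step 1. What may go wrong: slow transmetalation and C–O coupling at the hindered, electron-poor ortho-iodophenol, while protodeboronation or oxidative homocoupling consumes the alkenylboronate. Fallback, setting out from 1 and coming back at 3: acetylation of 1 (Ac2O, pyridine, 23 °C) should give 4-bromo-2-iodophenyl acetate F7, and carbonyl methylenation of this aryl ester with Cp2TiMe2 (toluene, 70 °C) should give 3.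

Further compounds
F1 | step 2 | 4-bromo-2-iodo-1-[(2-methylbut-3-yn-2-yl)oxy]benzene | C#CC(C)(C)Oc1ccc(Br)cc1I
F2 | step 6 | 2,2-dimethyl-8-(3-methylbut-2-en-1-yl)-2H-chromene-6-carbaldehyde | CC(C)=CCc1cc(C=O)cc2c1OC(C)(C)C=C2
F3 | step 6 | 1-[2-hydroxy-4-(methoxymethoxy)phenyl]ethan-1-one | CC(=O)c1ccc(OCOC)cc1O
F4 | step 6 | (E)-3-[2,2-dimethyl-8-(3-methylbut-2-en-1-yl)-2H-chromen-6-yl]-1-[2-hydroxy-4-(methoxymethoxy)phenyl]prop-2-en-1-one | COCOc1ccc(C(=O)/C=C/c2cc(CC=C(C)C)c3OC(C)(C)C=Cc3c2)c(O)c1
F5 | step 6 | racemic 2-[2,2-dimethyl-8-(3-methylbut-2-en-1-yl)-2H-chromen-6-yl]-7-(methoxymethoxy)-2,3-dihydro-4H-chromen-4-one | COCOc1ccc2C(=O)CC(Oc2c1)c1cc(CC=C(C)C)c2OC(C)(C)C=Cc2c1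
F6 | step 6 | racemic 2-[2,2-dimethyl-8-(3-methylbut-2-en-1-yl)-2H-chromen-6-yl]-7-hydroxy-2,3-dihydro-4H-chromen-4-one | CC(C)=CCc1cc(C2CC(=O)c3ccc(O)cc3O2)cc2c1OC(C)(C)C=C2
F7 | step 1 | 4-bromo-2-iodophenyl acetate | CC(=O)Oc1ccc(Br)cc1I
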